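C8–O and H5 lie 1,4 on the same face of ring B, anti to the C10 methyl (C20) and to C11, so C5–C6–C7–C8 with the C8 methyl and the C8 oxygen is read as a 5-methylfuran whose oxygen bridges C5 and C8.
Last disconnections: C13=C14 by Horner–Wadsworth–Emmons on a C13 methyl ketone, C11=C12 by Wittig on the C11 aldehyde, C3–Br from the C3 ketone via the axial alcohol and substitution with inversion.
trans-Decalin from the oxygen-bridged decalin: enol ether to C6 ketone, SmI2 cleavage of C5–O (C8–OH kept), C6 oxygen removed through the enol triflate.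
Rings A and B are formed together, in one step, by the intramolecular Diels–Alder reaction of the 3-methoxyfuran (C5=C6–C7=C8) with the tethered E-enoate (C9=C10), making C5–C10 and C8–C9.
Precursor from 5-methylfuran-3(2H)-one: O-methylation, C-lithiation and epoxide opening, gem-dimethylation (C4), enolate alkylation with a C5 bromo ester (C1, C10, C9, C11), CBS reduction (C3).

Key step: step 8

Remark on numbering: labdane numbering throughout (C3 = CHBr, C4 = CMe2, C5/C10 = ring fusion, C8 = C(OH)Me, C9 = chain-bearing CH, C11 = first chain carbon, C20 = methyl on C10); C15 ring compounds are named as drimanes with the same ring numbering. The target is (3R,5S,8S,9S,10R,13E).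
Assumption: methyl (2E)-4-bromo-3-methylbut-2-enoate (10) is used as the pure E isomer; commercial material containing the Z isomer is chromatographed first.
Remark on C3: the oxygen that steers the cycloaddition sits equatorial, where the bromine must finally be, so C3 is taken through the ketone and the axial alcohol before substitution with inversion; it is carried as a pivalate so that the hydride reduction of the C11 ester frees it.

Step 1
Reactants: 1 5-methylfuran-3(2H)-one
Product: 3 4-methoxy-2-methylfuran, via potassium 5-methylfuran-3-olate 2 (not isolated)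
Conditions: KN(SiMe3)2, THF/DMPU, −78 °C; then MeOTf, −78 → 0 °C
Reagents that add atoms: methyl trifluoromethanesulfonate, COS(=O)(=O)C(F)(F)F
Why: Deprotonation at C2 gives the aromatic furan-3-olate 2, an ambident enolate that a hard methylating agent in a dipolar medium alkylates on oxygen (O-alkylation of an enolate), which fixes the ring as the 3-methoxyfuran.

Step 2
Reactants: 3 4-methoxy-2-methylfuran; 4 2-methyloxirane (racemic)
Product: 6 1-(3-methoxy-5-methylfuran-2-yl)propan-2-ol (racemic), via (3-methoxy-5-methylfuran-2-yl)lithium 5 (not isolated)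
Conditions: n-BuLi, THF, −78 → 0 °C; then 4, −78 → 25 °C
Reagents that add atoms: 2-methyloxirane (4), CC1CO1
Why: Directed α-lithiation takes place at the ring carbon flanked by the ring oxygen and the methoxy group, and the furyllithium opens the epoxide at its unsubstituted carbon (SN2 epoxide opening); the racemic carbinol centre is removed in step 3.

Step 3
Reactants: 6 1-(3-methoxy-5-methylfuran-2-yl)propan-2-ol
Product: 7 1-(3-methoxy-5-methylfuran-2-yl)propan-2-one
Conditions: Pr4N[RuO4] (cat.), NMO, 4 Å MS, CH2Cl2, 25 °C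
Reagents that add atoms: none
Why: Ley–Griffith oxidation under neutral conditions turns the secondary alcohol into the ketone without touching the acid-sensitive methoxyfuran.

Step 4
Reactants: 7 1-(3-methoxy-5-methylfuran-2-yl)propan-2-one
Product: 9 3-(3-methoxy-5-methylfuran-2-yl)-3-methylbutan-2-one, via 3-(3-methoxy-5-methylfuran-2-yl)butan-2-one 8 (not isolated)
Conditions: NaH (2.2 equiv), MeI (2.5 equiv), THF, 0 → 25 °C
Reagents that add atoms: iodomethane, CI
Why: Both methyl groups enter at the doubly activated furfurylic α-carbon through the conjugated enolate (enolate C-alkylation, the monomethyl ketone 8 reacting on), so the quaternary C4 next to the furan is made by two methylations and not by a hindered carbon–carbon coupling to the ring.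

Step 5
Reactants: 9 3-(3-methoxy-5-methylfuran-2-yl)-3-methylbutan-2-one; 10 methyl (2E)-4-bromo-3-methylbut-2-enoate
Product: 12 methyl (2E)-7-(3-methoxy-5-methylfuran-2-yl)-3,7-dimethyl-6-oxooct-2-enoate, via lithium 3-(3-methoxy-5-methylfuran-2-yl)-3-methylbut-1-en-2-olate 11 (not isolated)
Conditions: LiN(i-Pr)2, THF, −78 °C; then 10, DMPU, −78 → −20 °C
Reagents that add atoms: methyl (2E)-4-bromo-3-methylbut-2-enoate (10), COC(=O)/C=C(\C)CBr
Why: Ketone 9 can enolise only at its methyl group, and the lithium enolate displaces the allylic bromide directly (SN2 enolate alkylation), which joins C2 to C1 and brings in C10, C9 and C11 with the E geometry of 10 untouched.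

Step 6
Reactants: 12 methyl (2E)-7-(3-methoxy-5-methylfuran-2-yl)-3,7-dimethyl-6-oxooct-2-enoate
Product: 13 methyl (2E,6R)-6-hydroxy-7-(3-methoxy-5-methylfuran-2-yl)-3,7-dimethyloct-2-enoate
Conditions: (S)-2-methyl-CBS-oxazaborolidine (cat.), BH3·SMe2, THF, −30 °C
Reagents that add atoms: none
Why: Corey–Bakshi–Shibata reduction, in which the tertiary-alkyl side of the ketone acts as the large group, so the (S)-catalyst should deliver hydride to the face that gives the (R)-carbinol, which is C3.

Step 7
Reactants: 13 methyl (2E,6R)-6-hydroxy-7-(3-methoxy-5-methylfuran-2-yl)-3,7-dimethyloct-2-enoate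
Product: 14 methyl (2E,6R)-6-(2,2-dimethylpropanoyloxy)-7-(3-methoxy-5-methylfuran-2-yl)-3,7-dimethyloct-2-enoate
Conditions: PivCl, DMAP (cat.), pyridine, 60 °C
Reagents that add atoms: 2,2-dimethylpropanoyl chloride, CC(C)(C)C(=O)Cl
Why: DMAP-catalysed acylation gives an ester without α-hydrogens that should survive the later acid, SmI2, enolate and palladium steps and is cleaved by the same hydride that reduces the C11 ester.

Step 8
Reactants: 14 methyl (2E,6R)-6-(2,2-dimethylpropanoyloxy)-7-(3-methoxy-5-methylfuran-2-yl)-3,7-dimethyloct-2-enoate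
Product: 15 methyl 5,8-epoxy-6-methoxy-3-pivaloyloxydrim-6-en-11-oate (C10 methyl and C9 ester anti to the oxygen bridge; C3 pivaloyloxy equatorial, cis to the C10 methyl)
Conditions: CH2Cl2 (trace 2,6-lutidine), 13 kbar, 25 °C; crude product taken on at once
Reagents that add atoms: none
Why: A concerted but asynchronous normal-demand [4+2] cycloaddition in which the 3-methoxyfuran, whose HOMO is raised by the methoxy group and is largest at C5, adds across the enoate so that nucleophilic C5 bonds to the electrophilic β-carbon C10 and C8 bonds to C9; the closest known reaction type is the intramolecular Diels–Alder reaction of 2-alkylfurans, 3-alkoxyfurans included, with tethered acrylates, and pressure is applied because the reaction has a large negative volume of activation and of reaction and is reversible at 1 bar. Ring A is closed as a six-membered carbocycle through the C5–C10 bond with the four-carbon tether C1–C4 in a chair held exo (syn to the oxygen bridge), the only geometry such a short tether allows and one that the C4 gem-dimethyl group favours, and ring B is closed at the same time as the oxygen-bridged six-membered ring C5–C6–C7–C8–C9–C10 (a 7-oxabicyclo[2.2.1]heptene). C5 and C8 are set together by suprafacial addition to the furan, which leaves the oxygen bridge on one face; C10 and C9 are set by the exo tether and by the E geometry of the enoate, which is transferred suprafacially so that the C10 methyl and the ester, cis on the alkene, both end up anti to the bridge. The face of the diene–dienophile pair that reacts, and with it the absolute configuration of C5, C8, C9 and C10, is decided by the C3 stereocentre, whose pivaloyloxy group takes the equatorial position of the chair-like tether, cis to the C10 methyl. The step needs this facial selectivity and enough conversion: the first rests on the equatorial preference next to the gem-dimethyl group, the second on pressure, the electron-rich furan and the Thorpe–Ingold effect, and any minor facial isomer is to be removed before C3 is oxidised in step 15.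

Step 9
Reactants: 15 methyl 5,8-epoxy-6-methoxy-3-pivaloyloxydrim-6-en-11-oate
Product: 16 methyl 5,8-epoxy-6-oxo-3-pivaloyloxydriman-11-oate
Conditions: 0.1 M HCl, THF/H2O, 0 °C
Reagents that add atoms: water, O
Why: Acid-catalysed hydrolysis of the enol ether (protonation at C7, hemiketal, loss of methanol) gives the C6 ketone, after which cycloreversion is no longer possible; dilute acid at 0 °C is chosen so that C7 protonation stays ahead of ionisation of the C8–O bond.

Step 10
Reactants: 16 methyl 5,8-epoxy-6-oxo-3-pivaloyloxydriman-11-oate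
Product: 18 methyl 8-hydroxy-6-oxo-3-pivaloyloxydriman-11-oate (trans-fused; H5 anti to the C10 methyl; C8 hydroxyl anti to C11), via samarium 5-en-6-olate 8-alkoxide 17 (not isolated)
Conditions: SmI2 (2.5 equiv), THF/MeOH, −78 °C
Reagents that add atoms: none
Why: SmI2 reduction of an α-alkoxy ketone, in which the C6 ketyl expels the α-oxygen so that only C5–O breaks and C8 keeps its oxygen and configuration, and the samarium enolate 17 should be protonated at C5 on the face the oxygen has left, anti to the axial C10 methyl, which gives the trans ring fusion.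

Step 11
Reactants: 18 methyl 8-hydroxy-6-oxo-3-pivaloyloxydriman-11-oate
Product: 19 methyl 6-oxo-3-pivaloyloxy-8-(triethylsilyloxy)driman-11-oate
Conditions: Et3SiOTf, 2,6-lutidine, CH2Cl2, −78 → 0 °C
Reagents that add atoms: triethylsilyl trifluoromethanesulfonate, CC[Si](CC)(CC)OS(=O)(=O)C(F)(F)F
Why: Silylation with a silyl triflate and a hindered pyridine protects the tertiary C8 hydroxyl, which closes off retro-aldol cleavage and dehydration of the β-hydroxy ketone in the steps that follow.

Step 12
Reactants: 19 methyl 6-oxo-3-pivaloyloxy-8-(triethylsilyloxy)driman-11-oate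
Product: 21 methyl 3-pivaloyloxy-8-(triethylsilyloxy)-6-(trifluoromethanesulfonyloxy)drim-6-en-11-oate, via potassium 6-en-6-olate 20 (not isolated)
Conditions: KN(SiMe3)2, THF, −78 °C; then PhNTf2, −78 → −20 °C
Reagents that add atoms: N-phenylbis(trifluoromethanesulfonimide), O=S(=O)(N(c1ccccc1)S(=O)(=O)C(F)(F)F)C(F)(F)F
Why: Kinetic deprotonation removes a C7 hydrogen and not the hindered C5 methine, and the potassium enolate 20 is triflated on oxygen (enol triflate formation); at low temperature the β-silyloxy group should not be expelled.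

Step 13
Reactants: 21 methyl 3-pivaloyloxy-8-(triethylsilyloxy)-6-(trifluoromethanesulfonyloxy)drim-6-en-11-oate
Product: 22 methyl 3-pivaloyloxy-8-(triethylsilyloxy)drim-6-en-11-oate
Conditions: Pd(OAc)2 (cat.), PPh3, HCO2H, Bu3N, DMF, 60 °C
Reagents that add atoms: none
Why: Palladium-catalysed formate reduction of an enol triflate, in which zerovalent palladium inserts into the C6–O bond, formate supplies hydride with loss of CO2 and reductive elimination leaves C6 as an alkene CH, so the C6 oxygen is gone.

Step 14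
Reactants: 22 methyl 3-pivaloyloxy-8-(triethylsilyloxy)drim-6-en-11-oate
Product: 23 8-(triethylsilyloxy)drim-6-ene-3,11-diol (C3 hydroxyl equatorial)
Conditions: LiAlH4, THF, 0 → 25 °C
Reagents that add atoms: none
Why: Hydride reduction of both esters gives the C11 primary alcohol and frees the C3 hydroxyl in one operation, while the silyl ether and the ring alkene are inert.

Step 15
Reactants: 23 8-(triethylsilyloxy)drim-6-ene-3,11-diol
Product: 24 3-oxo-8-(triethylsilyloxy)drim-6-en-11-al
Conditions: Pr4N[RuO4] (cat.), NMO (3 equiv), 4 Å MS, CH2Cl2, 25 °C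
Reagents that add atoms: none
Why: Ley–Griffith oxidation takes the primary alcohol to the C11 aldehyde and the secondary alcohol to the C3 ketone under neutral conditions that should neither epimerise C9 nor eliminate the β-silyloxy group.

Step 16
Reactants: 24 3-oxo-8-(triethylsilyloxy)drim-6-en-11-al; 25 1-(triphenyl-λ5-phosphanylidene)propan-2-one
Product: 26 (11E)-8-(triethylsilyloxy)-14,15-dinorlabda-6,11-diene-3,13-dione
Conditions: toluene, 100 °C
Reagents that add atoms: 1-(triphenyl-λ5-phosphanylidene)propan-2-one (25), CC(=O)C=P(c1ccccc1)(c1ccccc1)c1ccccc1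
Why: Wittig olefination with a stabilised ylide reacts only with the aldehyde, not with the neopentylic C3 ketone, and gives the E-enone that carries C12, C13 and C16.

Step 17
Reactants: 26 (11E)-8-(triethylsilyloxy)-14,15-dinorlabda-6,11-diene-3,13-dione
Product: 27 8-(triethylsilyloxy)-14,15-dinorlabdane-3,13-dione
Conditions: H2 (1 atm), Pd/C, EtOAc, 25 °C
Reagents that add atoms: none
Why: Heterogeneous hydrogenation saturates the conjugated C11=C12 bond and the cis-disubstituted C6=C7 bond, leaves both ketones and the silyl ether untouched and creates no stereocentre.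

Step 18
Reactants: 27 8-(triethylsilyloxy)-14,15-dinorlabdane-3,13-dione; 28 trimethyl phosphonoacetate
Product: 29 methyl (13E)-3-oxo-8-(triethylsilyloxy)labd-13-en-15-oate
Conditions: NaH, THF, 0 → 50 °C; E isomer separated by chromatography
Reagents that add atoms: trimethyl phosphonoacetate (28), COC(=O)CP(=O)(OC)OC
Why: Horner–Wadsworth–Emmons olefination takes place at the unhindered methyl ketone and not at the C3 ketone flanked by the C4 gem-dimethyl group, and favours the E-enoate (ester trans to the chain), the Z isomer being removed.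

Step 19
Reactants: 29 methyl (13E)-3-oxo-8-(triethylsilyloxy)labd-13-en-15-oate
Product: 30 methyl (13E)-3-hydroxy-8-(triethylsilyloxy)labd-13-en-15-oate (C3 hydroxyl axial, trans to the C10 methyl)
Conditions: LiBH(s-Bu)3, THF, −78 °C
Reagents that add atoms: none
Why: The bulky borohydride attacks the C3 ketone along the equatorial direction, as is known for 4,4-dimethyl-3-ketones of trans-decalins, and should give the axial alcohol, while the β,β-disubstituted enoate is not reduced at −78 °C.

Step 20
Reactants: 30 methyl (13E)-3-hydroxy-8-(triethylsilyloxy)labd-13-en-15-oate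
Product: 31 methyl (3R,13E)-3-bromo-8-(triethylsilyloxy)labd-13-en-15-oate (bromine equatorial, cis to the C10 methyl)
Conditions: CBr4, P(n-Oct)3, toluene, 70 °C
Reagents that add atoms: tetrabromomethane, BrC(Br)(Br)Br
Why: Appel reaction, in which the oxyphosphonium of the axial alcohol is displaced by bromide with inversion (SN2), which puts bromine equatorial as in the target; no free hydroxyl is left elsewhere in the molecule.

Step 21
Reactants: 31 methyl (3R,13E)-3-bromo-8-(triethylsilyloxy)labd-13-en-15-oate
Product: 32 (3R,13E)-3-bromo-8-(triethylsilyloxy)labd-13-en-15-ol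
Conditions: i-Bu2AlH (2.5 equiv), CH2Cl2, −78 °C
Reagents that add atoms: none
Why: 1,2-Reduction of the enoate by the aluminium hydride gives the E-allylic alcohol without touching the neopentylic secondary bromide or the silyl ether.

Step 22
Reactants: 32 (3R,13E)-3-bromo-8-(triethylsilyloxy)labd-13-en-15-ol
Product: 33 (3R,5S,8S,9S,10R,13E)-3-bromolabd-13-ene-8,15-diol
Conditions: HF·pyridine, pyridine, THF, 0 → 25 °C
Reagents that add atoms: none
Why: Fluoride cleaves the Si–O bond of the tertiary silyl ether (desilylation) under buffered conditions that leave the allylic alcohol, the tertiary alcohol and the bromide unchanged.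

Compound list
1 | 5-methylfuran-3(2H)-one | CC1=CC(=O)CO1 | starting material
2 | potassium 5-methylfuran-3-olate | Cc1cc([O-])co1.[K+] | intermediate (not isolated)
3 | 4-methoxy-2-methylfuran | COc1coc(C)c1 | intermediate
4 | 2-methyloxirane (racemic) | CC1CO1 | starting material
5 | (3-methoxy-5-methylfuran-2-yl)lithium | [Li]c1oc(C)cc1OC | intermediate (not isolated)
6 | 1-(3-methoxy-5-methylfuran-2-yl)propan-2-ol (racemic) | COc1cc(C)oc1CC(C)O | intermediate
7 | 1-(3-methoxy-5-methylfuran-2-yl)propan-2-one | COc1cc(C)oc1CC(C)=O | intermediate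
8 | 3-(3-methoxy-5-methylfuran-2-yl)butan-2-one (racemic) | COc1cc(C)oc1C(C)C(C)=O | intermediate (not isolated)
9 | 3-(3-methoxy-5-methylfuran-2-yl)-3-methylbutan-2-one | COc1cc(C)oc1C(C)(C)C(C)=O | intermediate
10 | methyl (2E)-4-bromo-3-methylbut-2-enoate | COC(=O)/C=C(\C)CBr | starting material
11 | lithium 3-(3-methoxy-5-methylfuran-2-yl)-3-methylbut-1-en-2-olate | [Li+].[O-]C(=C)C(C)(C)c1oc(C)cc1OC | intermediate (not isolated)
12 | methyl (2E)-7-(3-methoxy-5-methylfuran-2-yl)-3,7-dimethyl-6-oxooct-2-enoate | COC(=O)/C=C(\C)CCC(=O)C(C)(C)c1oc(C)cc1OC | intermediate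
13 | methyl (2E,6R)-6-hydroxy-7-(3-methoxy-5-methylfuran-2-yl)-3,7-dimethyloct-2-enoate | COC(=O)/C=C(\C)CC[C@@H](O)C(C)(C)c1oc(C)cc1OC | intermediate
14 | methyl (2E,6R)-6-(2,2-dimethylpropanoyloxy)-7-(3-methoxy-5-methylfuran-2-yl)-3,7-dimethyloct-2-enoate (key-step precursor) | COC(=O)/C=C(\C)CC[C@@H](OC(=O)C(C)(C)C)C(C)(C)c1oc(C)cc1OC | intermediate
15 | methyl 5,8-epoxy-6-methoxy-3-pivaloyloxydrim-6-en-11-oate (key-step product; C10 methyl and ester anti to the bridge, C3 oxygen equatorial) | COC(=O)[C@H]1[C@]2(C)CC[C@@H](OC(=O)C(C)(C)C)C(C)(C)[C@@]2(O3)C(OC)=C[C@@]13C | intermediate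
16 | methyl 5,8-epoxy-6-oxo-3-pivaloyloxydriman-11-oate | COC(=O)[C@H]1[C@]2(C)CC[C@@H](OC(=O)C(C)(C)C)C(C)(C)[C@@]2(O3)C(=O)C[C@@]13C | intermediate
17 | samarium 5-en-6-olate 8-alkoxide of methyl 8-hydroxy-6-oxo-3-pivaloyloxydriman-11-oate (trivalent samarium) | COC(=O)[C@H]1[C@]2(C)CC[C@@H](OC(=O)C(C)(C)C)C(C)(C)C2=C([O-])C[C@]1(C)[O-].[Sm+3].[Sm+3].[I-].[I-].[I-].[I-] | intermediate (not isolated)
18 | methyl 8-hydroxy-6-oxo-3-pivaloyloxydriman-11-oate (trans-fused) | COC(=O)[C@H]1[C@]2(C)CC[C@@H](OC(=O)C(C)(C)C)C(C)(C)[C@H]2C(=O)C[C@]1(C)O | intermediate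
19 | methyl 6-oxo-3-pivaloyloxy-8-(triethylsilyloxy)driman-11-oate | COC(=O)[C@H]1[C@]2(C)CC[C@@H](OC(=O)C(C)(C)C)C(C)(C)[C@H]2C(=O)C[C@]1(C)O[Si](CC)(CC)CC | intermediate
20 | potassium 6-en-6-olate of 19 | COC(=O)[C@H]1[C@]2(C)CC[C@@H](OC(=O)C(C)(C)C)C(C)(C)[C@H]2C([O-])=C[C@]1(C)O[Si](CC)(CC)CC.[K+] | intermediate (not isolated)
21 | methyl 3-pivaloyloxy-8-(triethylsilyloxy)-6-(trifluoromethanesulfonyloxy)drim-6-en-11-oate | COC(=O)[C@H]1[C@]2(C)CC[C@@H](OC(=O)C(C)(C)C)C(C)(C)[C@H]2C(OS(=O)(=O)C(F)(F)F)=C[C@]1(C)O[Si](CC)(CC)CC | intermediate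
22 | methyl 3-pivaloyloxy-8-(triethylsilyloxy)drim-6-en-11-oate | COC(=O)[C@H]1[C@]2(C)CC[C@@H](OC(=O)C(C)(C)C)C(C)(C)[C@H]2C=C[C@]1(C)O[Si](CC)(CC)CC | intermediate
23 | 8-(triethylsilyloxy)drim-6-ene-3,11-diol (C3 hydroxyl equatorial) | OC[C@H]1[C@]2(C)CC[C@@H](O)C(C)(C)[C@H]2C=C[C@]1(C)O[Si](CC)(CC)CC | intermediate
24 | 3-oxo-8-(triethylsilyloxy)drim-6-en-11-al | O=C[C@H]1[C@]2(C)CCC(=O)C(C)(C)[C@H]2C=C[C@]1(C)O[Si](CC)(CC)CC | intermediate
25 | 1-(triphenyl-λ5-phosphanylidene)propan-2-one | CC(=O)C=P(c1ccccc1)(c1ccccc1)c1ccccc1 | starting material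
26 | (11E)-8-(triethylsilyloxy)-14,15-dinorlabda-6,11-diene-3,13-dione | CC(=O)/C=C/[C@H]1[C@]2(C)CCC(=O)C(C)(C)[C@H]2C=C[C@]1(C)O[Si](CC)(CC)CC | intermediate
27 | 8-(triethylsilyloxy)-14,15-dinorlabdane-3,13-dione | CC(=O)CC[C@H]1[C@]2(C)CCC(=O)C(C)(C)[C@H]2CC[C@]1(C)O[Si](CC)(CC)CC | intermediate
28 | trimethyl phosphonoacetate | COC(=O)CP(=O)(OC)OC | starting material
29 | methyl (13E)-3-oxo-8-(triethylsilyloxy)labd-13-en-15-oate | COC(=O)/C=C(\C)CC[C@H]1[C@]2(C)CCC(=O)C(C)(C)[C@H]2CC[C@]1(C)O[Si](CC)(CC)CC | intermediate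
30 | methyl (13E)-3-hydroxy-8-(triethylsilyloxy)labd-13-en-15-oate (C3 hydroxyl axial) | COC(=O)/C=C(\C)CC[C@H]1[C@]2(C)CC[C@H](O)C(C)(C)[C@H]2CC[C@]1(C)O[Si](CC)(CC)CC | intermediate
31 | methyl (3R,13E)-3-bromo-8-(triethylsilyloxy)labd-13-en-15-oate | COC(=O)/C=C(\C)CC[C@H]1[C@]2(C)CC[C@@H](Br)C(C)(C)[C@H]2CC[C@]1(C)O[Si](CC)(CC)CC | intermediate
32 | (3R,13E)-3-bromo-8-(triethylsilyloxy)labd-13-en-15-ol | C/C(=C\CO)CC[C@H]1[C@]2(C)CC[C@@H](Br)C(C)(C)[C@H]2CC[C@]1(C)O[Si](CC)(CC)CC | intermediate
33 | (3R,5S,8S,9S,10R,13E)-3-bromolabd-13-ene-8,15-diol | C/C(=C\CO)CC[C@H]1[C@]2(C)CC[C@@H](Br)C(C)(C)[C@H]2CC[C@]1(C)O | target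

Total step count: 22. Longest linear sequence: 22 steps from 1 (4, 10, 25 and 28 are bought).

Steps most likely to fail

Step 8. The new C5–C10 bond joins two fully substituted carbons next to the C4 quaternary centre, so cycloreversion may keep pace with cycloaddition and conversion may stall; the pivaloyloxy group may also show too little equatorial preference, which would lower the facial selectivity. The fallback uses a dienophile of lower LUMO and sets out from 14. i-Bu2AlH at −78 °C should reduce the conjugated methyl ester ahead of the hindered pivalate to (3R,6E)-8-hydroxy-2-(3-methoxy-5-methylfuran-2-yl)-2,6-dimethyloct-6-en-3-yl pivalate F1. MnO2 in CH2Cl2 should then give the enal (3R,6E)-2-(3-methoxy-5-methylfuran-2-yl)-2,6-dimethyl-8-oxooct-6-en-3-yl pivalate F2. The enal cyclises by the same exo mode (40 °C at 1 bar or under pressure) to 5,8-epoxy-6-methoxy-3-pivaloyloxydrim-6-en-11-al F3. Dilute HCl in THF gives 5,8-epoxy-6-oxo-3-pivaloyloxydriman-11-al F4. Pinnick oxidation (NaClO2, NaH2PO4, 2-methylbut-2-ene) gives 5,8-epoxy-6-oxo-3-pivaloyloxydriman-11-oic acid F5, and Me3SiCHN2 in MeOH/toluene returns the route at 16.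

Step 20. The axial oxyphosphonium has a trans-diaxial hydrogen at C2 and a migrating methyl at C4, so elimination to the C2=C3 alkene or ring-A rearrangement may outrun displacement at the neopentylic carbon. The fallback puts bromine on an sp2 carbon and sets C3 by hydrogen-atom delivery; it sets out from 27. Selective ketalisation of the unhindered C13 ketone (1,2-bis(trimethylsilyloxy)ethane, Me3SiOTf cat., CH2Cl2, −78 °C) gives 13,13-ethylenedioxy-8-(triethylsilyloxy)-14,15-dinorlabdan-3-one F7. (PhO)3P, Br2 and Et3N in CH2Cl2 convert the C3 ketone into the vinyl bromide 3-bromo-13,13-ethylenedioxy-8-(triethylsilyloxy)-14,15-dinorlabd-2-ene F8. Hydrogen-atom-transfer hydrogenation (Mn(dpm)3 cat., PhSiH3, t-BuOOH, i-PrOH), which keeps the halogen and delivers hydrogen to the α-bromo radical along the axial direction, should give the equatorial bromide (3R)-3-bromo-13,13-ethylenedioxy-8-(triethylsilyloxy)-14,15-dinorlabdane F9. Mild hydrolysis (PPTS, acetone/H2O) gives (3R)-3-bromo-8-(triethylsilyloxy)-14,15-dinorlabdan-13-one F10, and the Horner–Wadsworth–Emmons reaction of step 18 with 28 returns the route at 31.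

Step 9. Ionisation of the tertiary C8–O bond, which is vinylogously activated by the methoxy group, may compete with protonation at C7 and open the bridge on the wrong side, with loss of the C8 stereocentre. The fallback unmasks the ketone without Brønsted acid and sets out from 15. NBS with NaHCO3 in THF/H2O at 0 °C (bromohydration of the enol ether, loss of methanol) should give methyl 7-bromo-5,8-epoxy-6-oxo-3-pivaloyloxydriman-11-oate F6 as a mixture of C7 epimers. Excess SmI2 in THF/MeOH at −78 °C then removes the C7 bromine and cleaves C5–O in one operation, which returns the route at 18.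

Further compounds
F1 | step 8 | (3R,6E)-8-hydroxy-2-(3-methoxy-5-methylfuran-2-yl)-2,6-dimethyloct-6-en-3-yl 2,2-dimethylpropanoate | OC/C=C(\C)CC[C@@H](OC(=O)C(C)(C)C)C(C)(C)c1oc(C)cc1OC
F2 | step 8 | (3R,6E)-2-(3-methoxy-5-methylfuran-2-yl)-2,6-dimethyl-8-oxooct-6-en-3-yl 2,2-dimethylpropanoate | O=C/C=C(\C)CC[C@@H](OC(=O)C(C)(C)C)C(C)(C)c1oc(C)cc1OC
F3 | step 8 | 5,8-epoxy-6-methoxy-3-pivaloyloxydrim-6-en-11-al | O=C[C@H]1[C@]2(C)CC[C@@H](OC(=O)C(C)(C)C)C(C)(C)[C@@]2(O3)C(OC)=C[C@@]13C
F4 | step 8 | 5,8-epoxy-6-oxo-3-pivaloyloxydriman-11-al | O=C[C@H]1[C@]2(C)CC[C@@H](OC(=O)C(C)(C)C)C(C)(C)[C@@]2(O3)C(=O)C[C@@]13C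
F5 | step 8 | 5,8-epoxy-6-oxo-3-pivaloyloxydriman-11-oic acid | OC(=O)[C@H]1[C@]2(C)CC[C@@H](OC(=O)C(C)(C)C)C(C)(C)[C@@]2(O3)C(=O)C[C@@]13C
F6 | step 9 | methyl 7-bromo-5,8-epoxy-6-oxo-3-pivaloyloxydriman-11-oate (C7 epimers) | COC(=O)[C@H]1[C@]2(C)CC[C@@H](OC(=O)C(C)(C)C)C(C)(C)[C@@]2(O3)C(=O)C(Br)[C@@]13C
F7 | step 20 | 13,13-ethylenedioxy-8-(triethylsilyloxy)-14,15-dinorlabdan-3-one | CC1(OCCO1)CC[C@H]2[C@]3(C)CCC(=O)C(C)(C)[C@H]3CC[C@]2(C)O[Si](CC)(CC)CC
F8 | step 20 | 3-bromo-13,13-ethylenedioxy-8-(triethylsilyloxy)-14,15-dinorlabd-2-ene | CC1(OCCO1)CC[C@H]2[C@]3(C)CC=C(Br)C(C)(C)[C@H]3CC[C@]2(C)O[Si](CC)(CC)CC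
F9 | step 20 | (3R)-3-bromo-13,13-ethylenedioxy-8-(triethylsilyloxy)-14,15-dinorlabdane | CC1(OCCO1)CC[C@H]2[C@]3(C)CC[C@@H](Br)C(C)(C)[C@H]3CC[C@]2(C)O[Si](CC)(CC)CC
F10 | step 20 | (3R)-3-bromo-8-(triethylsilyloxy)-14,15-dinorlabdan-13-one | CC(=O)CC[C@H]1[C@]2(C)CC[C@@H](Br)C(C)(C)[C@H]2CC[C@]1(C)O[Si](CC)(CC)CC
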